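It is easy to take a slow flask for one short of catalyst and to reach for more. Here a solid, J, gives the product Z under a catalyst, E, and you can turn two settings: the charge of E and the time.

| flask | J | E | remark | time |
|---|---|---|---|---|
| ash | 20 mM | 17 µM | run made earlier |  |
| alder | 20 mM | 120 µM | run made earlier |  |
| south-east | 20 mM | 20 µM |  | 30 h |
| north-west | 20 mM | 40 µM |  | 30 h |
| north-east | 20 mM | 80 µM |  | 30 h |
| north | 20 mM | 150 µM |  | 30 h |

| ash: time / h | ash: Z / % | alder: time / h | alder: Z / % |
|---|---|---|---|
| 3.00 | 4.9 | 3.00 | 8.9 |
| 6.00 | 11.7 | 6.00 | 16.8 |
| 10.0 | 19.8 | 10.0 | 26.5 |
| 12.0 | 23.3 | 12.0 | 31.2 |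
| 15.0 | 29.0 | 15.0 | 36.4 |

(each reading ± 0.3 percentage points)

1. amount of Z at the end, in percent of the J charged for south-east, north-west, north-east, north, in this order
2. how that number moves from the first to the last of them (falls all the way / hardly changes / rises all the way / falls, then rises / rises, then falls)

- solid, in amounts per volume of the solution: J
- at the start none of J is in solution
- a reading or a percentage of Z counts all its forms, free or not
- "hardly changes" means that all values lie within two and a half points (for a concentration: within two and a half percent of the largest)

Turn E first. By hand, a flask whose rate follows E should give 7.06 times the Z when you go from the ash run to the alder run. At 15.0 h, the alder run holds 1.26 times the Z of the ash run, which is less than that. Take as leverage, n, the logarithm of the ratio of Z between two flasks at one time over the logarithm of their ratio of E, the apparent order in E: here it is 0.116.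

Now turn time. At 3.00 h, n read from the same two runs was 0.305, so between these runs it shrinks from that time to the later one. The alder run also bends, gaining 8.9% in its first 3.00 h and 5.2 percentage points in its last 3.00 h.

My own reckoning is therefore a nearly level row, since even the n of 15.0 h turns the span of E in the row into a factor of 1.26, and n is falling. Carrying the last alder slope straight on to 30 h gives 62.4%, and if the curve keeps bending it ends below that line.

The forecast gives 59.2%, 60%, 60.2% and 60.3%, so the row hardly changes, with the height just under my line: “Dissolution therefore limits the rate, and the catalyst simply keeps up.”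

The flasks give 40.6%, 40.5%, 40.5% and 40.5%: the row hardly changes, at a height below the forecast.

    X + E ⇌ L + E, rate k1*[E]*[X] forward; the back reaction follows from the equilibrium constant (k = 89.0 M⁻¹ min⁻¹)
    Z ⇌ X (K = 1.00, k = 0.00110 min⁻¹)
    J ⇌ L, rate k3*(cs3 - [L]) while solid is left; crystals form when [L] > cs3 (solubility = 8.10 mM, k = 0.00340 min⁻¹)
    E + Z ⇌ D (K = 55.0 M⁻¹, k = 0.110 M⁻¹ min⁻¹)
    L + E ⇌ Z + E, rate k5*[L]*[E] forward; the back reaction follows from the equilibrium constant (K = 2.10, k = 250 M⁻¹ min⁻¹)

Used on the flasks at 15.0 h, n gives north the factor 1.26 over south-east, and they stand at 36.7% and 29.9%, a factor of 1.23. At 30 h, n between the same flasks is −0.00122. In south-east at that time, J is down to 0%, and the step between dissolved J, L, and free Z, taken by itself with both directions counted, has a relaxation half-life of 2.21 h, shorter than the run. The half-life of free Z by the forward rate alone of its path to the other product, X, is 11 h, also shorter than the run, and L, Z and X stand at 19.3%, 40.6% and 40.1%.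

The readings were generated by integration for substances that don't exist; noise was put on by code.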